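C1 is the alkene carbon carrying the C7 methylene benzoate, C2 the alkene CH, C3 and C4 the free carbinols, C5 the ring benzoate carbon, C6 the carbinol next to C1. The target is (3R,4S,5R,6R), with O4, O5 and O6 on one face and O3 on the other.
Feature: C4–C5–C6 is a masked dihydroxyacetone whose flanking oxygens O4 and O6 are cis and can share one acetonide. C3–C2=C1–C7 is a but-2-ynal that already holds the primary benzoate and the alkene oxidation level.
Endgame disconnections: the O5 benzoate comes from axial-selective opening of a cyclic orthobenzoate on the free tetraol, and the C5 carbinol from O3-directed hydride delivery to a C5 ketone.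
Key disconnection: C6–C1 (conjugate addition) and C4–C3 (aldol) are made in one (S)-proline-catalysed [3+3] annulation of 2,2-dimethyl-1,3-dioxan-5-one with 4-oxobut-2-yn-1-yl benzoate.
Ring order: the dioxane ring is bought, the carbocycle is the only ring made (step 3, giving a 2,4-dioxabicyclo[3.3.1]non-6-en-9-one), and the dioxane ring is opened again in step 5.
Key step: step 3

Assumption: the sense of induction in step 3 is taken from the Houk–List model for (S)-proline. Should the closure select the other enantiomer, (R)-proline is used and nothing else changes.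

Step 1
Reactants: 1 but-2-yne-1,4-diol; 2 benzoyl chloride
Product: 3 4-hydroxybut-2-yn-1-yl benzoate
Conditions: 1 (4 equiv), Et3N, DMAP (5 mol %), THF/CH2Cl2, 0 °C to rt
Reagents that add atoms: none
Why: DMAP-catalysed acylation of a symmetrical diol used in excess should stop statistically at the monoester, and the surplus water-soluble diol is washed out.

Step 2
Reactants: 3 4-hydroxybut-2-yn-1-yl benzoate
Product: 4 4-oxobut-2-yn-1-yl benzoate
Conditions: activated MnO2 (15 equiv), CH2Cl2, rt; used without storage
Reagents that add atoms: none
Why: Activated MnO2 oxidises propargylic alcohols to ynals under neutral conditions that leave the benzoate untouched and cannot over-oxidise.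

Step 3
Reactants: 4 4-oxobut-2-yn-1-yl benzoate; 5 2,2-dimethyl-1,3-dioxan-5-one
Product: 7 [(1S,5R,8R)-8-hydroxy-3,3-dimethyl-9-oxo-2,4-dioxabicyclo[3.3.1]non-6-en-6-yl]methyl benzoate, via Z-enal Michael adduct 6 (not isolated)
Conditions: (S)-proline (30 mol %), 5 (3 equiv), H2O (5 equiv), DMF, 4 added over 10 h, 23 °C then 40 °C
Reagents that add atoms: none
Why: Proposed new method: (S)-proline should turn 5 into its enamine, whose C6 adds to alkyne carbon C1 of 4 (C6–C1 bond), anti protonation of the resulting allenol at C2 places the formyl group cis to C6 to give Z-enal 6 (any E isomer drains into it through the dienamine), and a second enamine, formed toward the unsubstituted C4 with the C6 side chain held axial by A(1,3) strain, adds to the aldehyde (C4–C3 bond). The closest known reaction types are the stoichiometric alpha,alpha'-annulations of cyclic-ketone pyrrolidine enamines with acrolein and of 1,3-dioxan-5-one enamines with 2-(bromomethyl)acrylates to bicyclo[3.3.1]nonan-9-ones, the C-addition of enamines to alkynyl carbonyl compounds that opens the Bohlmann–Rahtz synthesis, and the proline-catalysed aldol reactions of 5; their merger into a catalytic annulation with an ynal is untested. The carbocycle closes by a 6-(enolendo)-exo-trig aldol addition, whereby the dioxane ring of 5 becomes the second three-atom bridge of the bicycle. C6–H of 6 is alpha to the ketone and gamma to the enal, so C6 should epimerise freely and the closure acts as a dynamic kinetic resolution: the carboxyl group on one face of the anti enamine binds the aldehyde oxygen (Houk–List model) and sets C4 as S, the bridge then allows only C6 R (O4 and O6 cis), and the hydrogen-bonded oxygen lies gauche to C5, so that O3 ends pseudoaxial and trans to O4 (C3 R). The step needs 1,4- over 1,2-addition and C- over N-attack on 4: the 1,2-aldol adduct, the 2H-pyranol tautomer of 6 and the beta-amino enal form reversibly or re-enter by addition–elimination, whereas 7 holds both alpha-hydrogens at bridgeheads and can neither enolise nor dehydrate (Bredt's rule), so it is the sink, and slow addition of 4 to excess 5 keeps the side equilibria small. A secondary amine with an internal acid is chosen because bulky prolinol silyl ethers condense with 4 but not with a ketone and would end in a Mannich closure that holds the amine at C3, while a primary amine would be lost as a pyridinium salt from the Z-ene-1,5-dicarbonyl unit of 6.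

Step 4
Reactants: 7 [(1S,5R,8R)-8-hydroxy-3,3-dimethyl-9-oxo-2,4-dioxabicyclo[3.3.1]non-6-en-6-yl]methyl benzoate
Product: 8 [(1S,5R,8R,9R)-8,9-dihydroxy-3,3-dimethyl-2,4-dioxabicyclo[3.3.1]non-6-en-6-yl]methyl benzoate
Conditions: Me4NBH(OAc)3 (6 equiv), MeCN/AcOH 1:1, −35 to −20 °C; aq. NaHCO3
Reagents that add atoms: none
Why: Evans–Saksena directed reduction: the pseudoaxial O3–H exchanges an acetate on boron and the bound hydride reaches C5 across the 1,3-diaxial gap on the carbocycle face, so O5 should end cis to O4 and O6 and 1,3-anti to O3 (C5 R), while the reagent is too weak to attack from the open dioxane face or to touch the esters.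

Step 5
Reactants: 8 [(1S,5R,8R,9R)-8,9-dihydroxy-3,3-dimethyl-2,4-dioxabicyclo[3.3.1]non-6-en-6-yl]methyl benzoate
Product: 9 [(3R,4S,5R,6R)-3,4,5,6-tetrahydroxycyclohex-1-en-1-yl]methyl benzoate
Conditions: AcOH/H2O 4:1, 40 °C
Reagents that add atoms: none
Why: Acid-catalysed acetal hydrolysis: the acetonide spans two axial oxygens of the carbocycle and is strained, so it should fall off under conditions too mild for ester migration or allylic ionisation.

Step 6
Reactants: 9 [(3R,4S,5R,6R)-3,4,5,6-tetrahydroxycyclohex-1-en-1-yl]methyl benzoate; 10 trimethyl orthobenzoate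
Product: 13 [(3R,4S,5R,6R)-5-(benzoyloxy)-3,4,6-trihydroxycyclohex-1-en-1-yl]methyl benzoate, via 4,5-orthobenzoate 11 (not isolated), via 5,6-orthobenzoate 12 (not isolated)
Conditions: 10 (1.3 equiv), CSA (5 mol %), MeCN, rt; then AcOH/H2O 4:1, 0 °C to rt
Reagents that add atoms: water, O
Why: Acid-catalysed orthoester exchange should engage only the cis-vicinal pairs O4/O5 and O5/O6, and in the favoured half-chair (O3, O4 and O6 equatorial-type, O5 axial) the stereoelectronically controlled hydrolysis of either cyclic orthoester leaves the ester on the axial oxygen, so both intermediates converge on the O5 benzoate without touching a stereocentre.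

Compound list
1 | but-2-yne-1,4-diol | OCC#CCO | starting material
2 | benzoyl chloride | O=C(Cl)c1ccccc1 | starting material
3 | 4-hydroxybut-2-yn-1-yl benzoate | O=C(OCC#CCO)c1ccccc1 | intermediate
4 | 4-oxobut-2-yn-1-yl benzoate | O=CC#CCOC(=O)c1ccccc1 | intermediate
5 | 2,2-dimethyl-1,3-dioxan-5-one | CC1(C)OCC(=O)CO1 | starting material
6 | (2Z)-2-[(4R)-2,2-dimethyl-5-oxo-1,3-dioxan-4-yl]-4-oxobut-2-en-1-yl benzoate (formyl cis to the dioxanyl group; reacting C6 epimer drawn) | O=C/C=C(/COC(=O)c1ccccc1)[C@H]1OC(C)(C)OCC1=O | intermediate
7 | [(1S,5R,8R)-8-hydroxy-3,3-dimethyl-9-oxo-2,4-dioxabicyclo[3.3.1]non-6-en-6-yl]methyl benzoate (acetonide bridging cis O4/O6, C5 ketone, O3 trans to O4) | O=C(OCC1=C[C@@H](O)[C@@H]2OC(C)(C)O[C@H]1C2=O)c1ccccc1 | intermediate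
8 | [(1S,5R,8R,9R)-8,9-dihydroxy-3,3-dimethyl-2,4-dioxabicyclo[3.3.1]non-6-en-6-yl]methyl benzoate (O5 on the dioxane side, cis to O4/O6) | O=C(OCC1=C[C@@H](O)[C@@H]2OC(C)(C)O[C@H]1[C@H]2O)c1ccccc1 | intermediate
9 | [(3R,4S,5R,6R)-3,4,5,6-tetrahydroxycyclohex-1-en-1-yl]methyl benzoate | O=C(OCC1=C[C@@H](O)[C@H](O)[C@H](O)[C@@H]1O)c1ccccc1 | intermediate
10 | trimethyl orthobenzoate | COC(OC)(OC)c1ccccc1 | starting material
11 | cyclic methyl orthobenzoate of 9 on O4/O5 (either configuration at the orthoester carbon) | O=C(OCC1=C[C@@H](O)[C@@H]2OC(OC)(c3ccccc3)O[C@@H]2[C@@H]1O)c1ccccc1 | intermediate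
12 | cyclic methyl orthobenzoate of 9 on O5/O6 (either configuration at the orthoester carbon) | O=C(OCC1=C[C@@H](O)[C@H](O)[C@@H]2OC(OC)(c3ccccc3)O[C@H]12)c1ccccc1 | intermediate
13 | [(3R,4S,5R,6R)-5-(benzoyloxy)-3,4,6-trihydroxycyclohex-1-en-1-yl]methyl benzoate | O=C(OCC1=C[C@@H](O)[C@H](O)[C@H](OC(=O)c2ccccc2)[C@@H]1O)c1ccccc1 | target

Total step count: 6
Longest linear sequence: 6 steps (1, 3, 4, 7, 8, 9, 13)

Steps most likely to fail

**Step 3.**
- What may go wrong: 1,2-addition to the formyl group may outrun conjugate addition. The catalyst may be consumed by aza-Michael addition to the ynal. The aldol closure may revert because the enal loses conjugation and the bicycle is strained. The closure may discriminate poorly between the two C6 epimers.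
- Fallback (known chemistry, the same two bonds made one at a time in reverse order): it sets out from 4 and 5 and comes back at 7.
- (S)-Proline in DMF at 4 °C is used for its default reaction, the intermolecular anti aldol addition of 5 to the aldehyde of 4 (C4–C3 bond). This gives the anti aldol adduct F1, with C4 S as required and C3 epimeric.
- TBSOTf/Et3N in CH2Cl2 silylates O3 and enolises the ketone toward the unsubstituted C6, giving the bis-silyl enol ether F2.
- [(2-biphenylyl)(t-Bu)2P]AuNTf2 (5 mol %) in wet acetone closes the C6–C1 bond by 6-endo-dig carbocyclisation of the silyl enol ether onto the alkyne. This reaction type is established for cyclic silyl enol ethers with a three-atom alkynyl tether on the way to bicyclo[3.3.1]nonenones. The reversible acyloxy shift of the propargylic benzoate is drained by the irreversible C–C bond formation. The product is the 3-epi silyl ether F3.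
- HF·pyridine in THF frees the 3-epi alcohol F4.
- The equatorial allylic hydroxyl of F4 is inverted by a Mitsunobu reaction with chloroacetic acid (PPh3, DIAD, toluene). Elimination is excluded because C4 is a bridgehead. This gives the inverted chloroacetate F5.
- Thiourea/NaHCO3 in EtOH removes the chloroacetyl group beside the benzoate and delivers 7.

**Step 4.**
- What may go wrong: ligand exchange at the pseudoaxial O3 may be slow, or the beta-hydroxy ketone or the strained acetonide may open in the acetic acid medium. Either would let undirected hydride attack from the open dioxane face compete and would erode facial selectivity at C5.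
- Fallback: it sets out from 7 and comes back at 13, bypassing steps 5 and 6.
- An Evans–Tishchenko reduction (SmI2 30 mol %, acetaldehyde, THF, −10 °C) delivers the hydride from the O3 hemiacetal to the same face of C5 in a neutral medium. It gives the 3-O-acetate F6 with O5–H free, so the two hydroxyls are told apart by the reduction itself.
- BzCl/DMAP/pyridine then gives the 3-O-acetyl 5-O-benzoate F7.
- HCl in MeOH removes the acetonide and, selectively over the benzoates, the acetate, giving 13.

**Step 6.**
- What may go wrong: orthoester exchange may engage another hydroxyl pair. The axial preference in the opening may be incomplete. The acyl group may migrate from the axial O5 to O4 or O6 during hydrolysis or isolation.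
- Fallback: it sets out from 8 and comes back at 13, replacing stereoelectronic control by protecting-group control.
- TESCl/imidazole in CH2Cl2 at −20 °C silylates the allylic O3, which has only one branched neighbour, to give the 3-O-triethylsilyl ether F8.
- BzCl/DMAP/pyridine acylates the remaining O5–H to give the 3-O-triethylsilyl 5-O-benzoate F9.
- TFA/H2O/CH2Cl2 at 0 °C removes the silyl ether and the acetonide in one operation to give 13.

Further compounds
F1 | step 3 | (4S)-4-[(4S)-2,2-dimethyl-5-oxo-1,3-dioxan-4-yl]-4-hydroxybut-2-yn-1-yl benzoate | O=C(OCC#C[C@H](O)[C@@H]1OC(C)(C)OCC1=O)c1ccccc1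
F2 | step 3 | O3-TBS ether and C5=C6 TBS enol ether of F1 | O=C(OCC#C[C@H](O[Si](C)(C)C(C)(C)C)[C@@H]1OC(C)(C)OC=C1O[Si](C)(C)C(C)(C)C)c1ccccc1
F3 | step 3 | 3-O-TBS ether of the C3 epimer of 7 | O=C(OCC1=C[C@H](O[Si](C)(C)C(C)(C)C)[C@@H]2OC(C)(C)O[C@H]1C2=O)c1ccccc1
F4 | step 3 | C3 epimer of 7 (O3 equatorial, cis to O4) | O=C(OCC1=C[C@H](O)[C@@H]2OC(C)(C)O[C@H]1C2=O)c1ccccc1
F5 | step 3 | 3-O-chloroacetate of 7 | O=C(OCC1=C[C@@H](OC(=O)CCl)[C@@H]2OC(C)(C)O[C@H]1C2=O)c1ccccc1
F6 | step 4 | 3-O-acetate of 8 | O=C(OCC1=C[C@@H](OC(C)=O)[C@@H]2OC(C)(C)O[C@H]1[C@H]2O)c1ccccc1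
F7 | step 4 | 3-O-acetate 5-O-benzoate of 8 | O=C(OCC1=C[C@@H](OC(C)=O)[C@@H]2OC(C)(C)O[C@H]1[C@H]2OC(=O)c3ccccc3)c1ccccc1
F8 | step 6 | 3-O-triethylsilyl ether of 8 | O=C(OCC1=C[C@@H](O[Si](CC)(CC)CC)[C@@H]2OC(C)(C)O[C@H]1[C@H]2O)c1ccccc1
F9 | step 6 | 3-O-triethylsilyl ether 5-O-benzoate of 8 | O=C(OCC1=C[C@@H](O[Si](CC)(CC)CC)[C@@H]2OC(C)(C)O[C@H]1[C@H]2OC(=O)c3ccccc3)c1ccccc1
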